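Assumption: read from the structure, the descriptors are (2R,4S), which places the C2 methyl and the C4 naphthyl group trans on the pyran ring; the route is planned for this isomer.

## The problem

Cladonaphchrom A (16) is a chroman (O1, C2, C3, C4, C4a, C5–C8, C8a) whose benzo ring, ring A, is a resorcinol. One resorcinol oxygen is O1 of the pyran ring and the other is the free phenol at C5. C4 carries a 4,5-dimethoxynaphthalen-1-yl group and C2 a methyl group; the two stereocentres, C2 (R) and C4 (S), are 1,3-related and trans. C2 is a plain secondary alkyl aryl ether carbon that can be taken from the chiral pool, and once in place it is the only internal handle for C4. C4 is the hard centre: it is wedged between the C5 oxygen of ring A and the peri hydrogen of the naphthalene. The two resorcinol oxygens must be told apart early, because a late symmetric diol can only be differentiated statistically. The peri-dimethoxynaphthalene is very electron-rich and will not stand peracids, halogenating agents, ether-cleaving Lewis acids or long exposure to cations, and the phenol needs one protecting group that lasts to the end. The enabling feature is that C4–H is doubly benzylic (ring A and naphthalene C1) while C3 is an unsubstituted methylene bonded to the chiral-pool carbon C2. A carbanion at C4 can therefore make C3–C4 by displacing a leaving group on C3, and the same acidity allows C4 to be corrected afterwards.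

## Retrosynthesis

**16 to 15 (O–benzyl bond).** The C5 phenol is carried as its benzyl ether 15. Benzyl is chosen over an acetal because it must survive trifluoroacetic acid, LiAlH4 and a lithium amide, and it is removed by neutral hydrogenolysis that touches neither stereocentre. An acid-labile group here would be lost in the deoxygenation of step 4 and would force a statistical re-protection.

**15 to 13 (C3–C4 bond, the key cut).** Cutting O1–C2 instead would require C4 to be set in an open chain with no control element. Cutting C4–C4a would ask a Friedel–Crafts reaction to attack the position between the two oxygens, not the favoured position para to oxygen. The C3–C4 cut leads to diarylmethane 13, which has only the easy stereocentre. The forward reaction needs a base that removes the C4 proton (giving 14) without eliminating HCl, and a ring closure that places the naphthyl group trans to the C2 methyl.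

**13 to 12 to 11 to 9 and 10 (C–Cl, then the aryl O–C2 bond).** The chloride comes from primary alcohol 12 and that from ester 11. Ester 11 is disconnected at the ether bond to phenol 9 and ethyl (S)-lactate 10. A Mitsunobu reaction inverts the lactate carbon to the (R) configuration needed at C2, and the descriptor stays (R) through 12, 13 and 15 because the priority order does not change. Chloride is preferred to a sulfonate because it tolerates a strong amide base; a β-chloro alcohol as direct Mitsunobu partner would be shorter, but substitution next to a chloromethyl group is sluggish.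

**9 to 7 to 5 and 3 (C4–C4a bond and the C4 oxygen).** Phenol 9 comes from carbinol 7 by ionic deoxygenation, and 7 from addition of aryllithium 6 to aldehyde 3. The methoxymethyl ether in 5 directs lithiation to the carbon between the two oxygens. It then falls off in the same acidic step that removes the carbinol oxygen (via 8), while the benzyl ether stays. The two resorcinol oxygens are thus differentiated without a statistical step.

**3 to 1 and 5 to 4.** Aldehyde 3 is the Vilsmeier product of 1,8-dimethoxynaphthalene 1 (via iminium salt 2). Ether 5 is the methoxymethyl ether of commercial 3-(benzyloxy)phenol 4.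

## Roads not taken

**Alternative 1: ring A built last by Danheiser benzannulation.**
- Cut: C4a–C8a, C5–C6 and C8–C8a, so that ring A is assembled from cyclobutenone A3 and siloxyalkyne A2, which already carries both stereocentres.
- Forward key step: heating opens A3 to its ketene valence isomer, which adds to A2; a second ring opening and a 6π-electrocyclisation then give phenol A1.
- Merits: the mechanism puts the free hydroxyl where O1 will be and the silyl ether at C5, so the two oxygens are differentiated without any protecting-group logic. In this respect it is better than the chosen plan.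
- Weak points: A2 needs two stereocentres set separately in an open chain, one of them benzylic and propargylic. Parent A3 is volatile and prone to polymerise. After A1 the pyran must still be closed (selective unmasking of the secondary alcohol, Mitsunobu inversion) and the aryl silyl ether removed.
- Comparison: much effort goes into building the cheapest part of the molecule. The chosen plan buys the same differentiation with one protection step from 4 and derives both stereocentres from one chiral-pool ester.

**Alternative 2: Baeyer–Villiger oxygen insertion into a 3-arylindanone.**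
- Cut: O1–C8a and O1–C2, leading back to indanone A5.
- Forward key step: a peracid adds to the ketone of A5 and the aryl carbon migrates to oxygen, giving lactone A4.
- Merits: C4 could be set under catalyst control by an asymmetric conjugate arylation leading to A5, independent of C2. That is a real advantage over the substrate-controlled closure of step 8.
- Weak points: the peracid meets the peri-dimethoxynaphthalene, the most oxidisable part of the molecule. The lactone carbonyl of A4 must then become a methyl-bearing carbon with trans configuration; methyl addition and lactol reduction would normally deliver hydride so as to give the cis isomer. Several extra steps follow the key step.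
- Comparison: the chosen plan has no oxidant anywhere, and its C2 configuration is fixed before the ring exists.

**Alternative 3: quinone methide hetero-Diels–Alder with a vinyl ether.**
- Cut: C3–C4 and O1–C2 together.
- Forward key step: a chiral phosphoric acid dehydrates triol A7 to the ortho-quinone methide, which adds ethyl vinyl ether A8 to give acetal A6.
- Merits: this is the shortest road to the chroman ring, since A7 is close to 7 of the chosen route. It makes two bonds at once and sets C4 by catalyst control. In step count it beats the chosen plan.
- Weak points: C2 of A6 carries ethoxy, not methyl. Exchange through the oxocarbenium ion with a methyl nucleophile must give the 2,4-trans product, and that facial preference is not assured. Enantiocontrol with a 2,6-dihydroxyaryl carbinol bearing a peri-substituted naphthyl group would need catalyst development. The second phenol is unprotected throughout.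
- Comparison: against the shorter count the chosen plan sets a C2 configuration that is bought and cannot drift, no catalyst optimisation, and a C4 centre that can be corrected by equilibration.

Key step: step 8

## Route

Step 1
Reactants: 1 1,8-dimethoxynaphthalene
Product: 3 4,5-dimethoxynaphthalene-1-carbaldehyde, via iminium salt 2 (not isolated)
Conditions: POCl3, DMF, 0 °C to 80 °C; then ice–water
Reagents that add atoms: N,N-dimethylformamide CN(C)C=O; water O
Why: Vilsmeier–Haack formylation; the chloroiminium ion should attack C4, para to a methoxy group and the most nucleophilic open position, and the aryl iminium salt 2 is hydrolysed on work-up.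

Step 2
Reactants: 4 3-(benzyloxy)phenol
Product: 5 1-(benzyloxy)-3-(methoxymethoxy)benzene
Conditions: MOMCl, i-Pr2NEt, CH2Cl2, 0 °C to rt
Reagents that add atoms: chloromethyl methyl ether COCCl
Why: Standard O-alkylation of a phenol to its methoxymethyl ether, which installs the directing group for step 3 and the acid-labile partner of the benzyl ether.

Step 3
Reactants: 5 1-(benzyloxy)-3-(methoxymethoxy)benzene; 3 4,5-dimethoxynaphthalene-1-carbaldehyde
Product: 7 [2-(benzyloxy)-6-(methoxymethoxy)phenyl](4,5-dimethoxynaphthalen-1-yl)methanol (racemic), via aryllithium 6 (not isolated)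
Conditions: n-BuLi, THF, 0 °C; then 3, −78 °C to rt; then H2O
Reagents that add atoms: none
Why: Directed ortho-metalation at the carbon flanked by both ether oxygens, followed by 1,2-addition of the aryllithium to the aldehyde; the carbinol centre is formed as a racemate and is erased in step 4.

Step 4
Reactants: 7 [2-(benzyloxy)-6-(methoxymethoxy)phenyl](4,5-dimethoxynaphthalen-1-yl)methanol
Product: 9 3-(benzyloxy)-2-[(4,5-dimethoxynaphthalen-1-yl)methyl]phenol, via MOM-protected diarylmethane 8 (not isolated)
Conditions: Et3SiH, CF3CO2H, CH2Cl2, 0 °C to rt
Reagents that add atoms: none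
Why: Ionic hydrogenation; the doubly aryl-stabilised cation forms readily and is trapped by the silane, after which the same acid should cleave the methoxymethyl ether (excess silane scavenging the methoxymethyl cation) while the benzyl ether persists, so the two resorcinol oxygens emerge differentiated.

Step 5
Reactants: 9 3-(benzyloxy)-2-[(4,5-dimethoxynaphthalen-1-yl)methyl]phenol; 10 ethyl (S)-lactate
Product: 11 ethyl (2R)-2-{3-(benzyloxy)-2-[(4,5-dimethoxynaphthalen-1-yl)methyl]phenoxy}propanoate
Conditions: PPh3, DIAD, THF, 0 °C to rt
Reagents that add atoms: none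
Why: Mitsunobu etherification; the phenoxide displaces the activated lactate oxygen by SN2 with inversion, which converts the (S) centre of 10 into the (R) centre that becomes C2.

Step 6
Reactants: 11 ethyl (2R)-2-{3-(benzyloxy)-2-[(4,5-dimethoxynaphthalen-1-yl)methyl]phenoxy}propanoate
Product: 12 (2R)-2-{3-(benzyloxy)-2-[(4,5-dimethoxynaphthalen-1-yl)methyl]phenoxy}propan-1-ol
Conditions: LiAlH4, THF, 0 °C; then H2O
Reagents that add atoms: none
Why: Hydride reduction of an ester to the primary alcohol; at 0 °C reduction should be much faster than enolisation, so the α-aryloxy stereocentre is retained.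

Step 7
Reactants: 12 (2R)-2-{3-(benzyloxy)-2-[(4,5-dimethoxynaphthalen-1-yl)methyl]phenoxy}propan-1-ol
Product: 13 1-(benzyloxy)-3-{[(2R)-1-chloropropan-2-yl]oxy}-2-[(4,5-dimethoxynaphthalen-1-yl)methyl]benzene
Conditions: PPh3, CCl4, CH2Cl2, 40 °C
Reagents that add atoms: carbon tetrachloride ClC(Cl)(Cl)Cl
Why: Appel chlorination of a primary alcohol under neutral conditions; substitution occurs at the primary carbon, so the adjacent stereocentre is untouched and the electron-rich arenes see no electrophilic chlorine.

Step 8
Reactants: 13 1-(benzyloxy)-3-{[(2R)-1-chloropropan-2-yl]oxy}-2-[(4,5-dimethoxynaphthalen-1-yl)methyl]benzene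
Product: 15 (2R,4S)-5-(benzyloxy)-4-(4,5-dimethoxynaphthalen-1-yl)-2-methylchromane, via diarylmethyllithium 14 (not isolated)
Conditions: LiN(i-Pr)2 (LDA), THF, −78 °C to 0 °C; then H2O
Reagents that add atoms: none
Why: LDA removes a C4 proton of 13, the only doubly benzylic C–H in the molecule, and the diarylmethyllithium 14 displaces chloride at the primary carbon C3 by intramolecular SN2 attack, forming C3–C4; the closest known reaction type is the intramolecular alkylation of laterally metalated diarylmethanes. The pyran ring (C4, C4a, C8a, O1, C2, C3) closes in the 6-exo-tet mode, with chloride leaving outside the new ring. Ring A, with two ortho oxygens, is twisted out of the carbanion plane, so the charge is delocalised mainly into the naphthalene and the carbanion p orbital lies near the plane of ring A, pointing at the side chain on O1. The C2 stereocentre from step 5 controls C4: in the chair-like transition state the C2 methyl sits equatorial and the naphthyl group should take the pseudoaxial position, because the pseudoequatorial one would push it into the C5 benzyloxy group. Methyl equatorial with naphthyl pseudoaxial is the 2,4-trans arrangement, that is (2R,4S). The step needs chemoselectivity for C4–H removal over E2 loss of HCl and over metalation of the benzyl ether; the hindered amide base, the far higher acidity of the diarylmethane C–H assisted by the flanking ether oxygens, the low E2 reactivity of a primary chloride and the irreversible ring closure are expected to secure it. It also needs trans diastereoselectivity, which rests on the conformational argument above and is backed by the fact that C4–H of 15 is still doubly benzylic, so the trans isomer, expected to be the more stable one for the same peri reason, can also be reached by base equilibration.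

Step 9
Reactants: 15 (2R,4S)-5-(benzyloxy)-4-(4,5-dimethoxynaphthalen-1-yl)-2-methylchromane
Product: 16 Cladonaphchrom A, (2R,4S)-4-(4,5-dimethoxynaphthalen-1-yl)-2-methylchroman-5-ol
Conditions: H2 (1 atm), Pd/C, EtOAc/MeOH, rt
Reagents that add atoms: none
Why: Catalytic hydrogenolysis of the benzyl aryl ether under neutral conditions; the methyl ethers, the alkyl aryl ether at C2 and both stereocentres should be unaffected.

## Compound list

1 | 1,8-dimethoxynaphthalene | COc1cccc2cccc(OC)c12 | starting material
2 | N-[(4,5-dimethoxynaphthalen-1-yl)methylidene]-N-methylmethanaminium chloride | COc1cccc2c(C=[N+](C)C)ccc(OC)c12.[Cl-] | intermediate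
3 | 4,5-dimethoxynaphthalene-1-carbaldehyde | COc1cccc2c(C=O)ccc(OC)c12 | intermediate
4 | 3-(benzyloxy)phenol | Oc1cccc(OCc2ccccc2)c1 | starting material
5 | 1-(benzyloxy)-3-(methoxymethoxy)benzene | COCOc1cccc(OCc2ccccc2)c1 | intermediate
6 | [2-(benzyloxy)-6-(methoxymethoxy)phenyl]lithium | [Li]c1c(OCOC)cccc1OCc1ccccc1 | intermediate
7 | [2-(benzyloxy)-6-(methoxymethoxy)phenyl](4,5-dimethoxynaphthalen-1-yl)methanol (racemic) | COc1cccc2c(C(O)c3c(OCOC)cccc3OCc3ccccc3)ccc(OC)c12 | intermediate
8 | 1-(benzyloxy)-2-[(4,5-dimethoxynaphthalen-1-yl)methyl]-3-(methoxymethoxy)benzene | COc1cccc2c(Cc3c(OCOC)cccc3OCc3ccccc3)ccc(OC)c12 | intermediate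
9 | 3-(benzyloxy)-2-[(4,5-dimethoxynaphthalen-1-yl)methyl]phenol | COc1cccc2c(Cc3c(O)cccc3OCc3ccccc3)ccc(OC)c12 | intermediate
10 | ethyl (S)-lactate, ethyl (2S)-2-hydroxypropanoate | CCOC(=O)[C@H](C)O | starting material
11 | ethyl (2R)-2-{3-(benzyloxy)-2-[(4,5-dimethoxynaphthalen-1-yl)methyl]phenoxy}propanoate | CCOC(=O)[C@@H](C)Oc1cccc(OCc2ccccc2)c1Cc1ccc(OC)c2c(OC)cccc12 | intermediate
12 | (2R)-2-{3-(benzyloxy)-2-[(4,5-dimethoxynaphthalen-1-yl)methyl]phenoxy}propan-1-ol | OC[C@@H](C)Oc1cccc(OCc2ccccc2)c1Cc1ccc(OC)c2c(OC)cccc12 | intermediate
13 | 1-(benzyloxy)-3-{[(2R)-1-chloropropan-2-yl]oxy}-2-[(4,5-dimethoxynaphthalen-1-yl)methyl]benzene | ClC[C@@H](C)Oc1cccc(OCc2ccccc2)c1Cc1ccc(OC)c2c(OC)cccc12 | intermediate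
14 | [(2-(benzyloxy)-6-{[(2R)-1-chloropropan-2-yl]oxy}phenyl)(4,5-dimethoxynaphthalen-1-yl)methyl]lithium | ClC[C@@H](C)Oc1cccc(OCc2ccccc2)c1C([Li])c1ccc(OC)c2c(OC)cccc12 | intermediate
15 | (2R,4S)-5-(benzyloxy)-4-(4,5-dimethoxynaphthalen-1-yl)-2-methylchromane | COc1cccc2c([C@@H]3C[C@@H](C)Oc4cccc(OCc5ccccc5)c43)ccc(OC)c12 | intermediate
16 | Cladonaphchrom A, (2R,4S)-4-(4,5-dimethoxynaphthalen-1-yl)-2-methylchroman-5-ol | COc1cccc2c([C@@H]3C[C@@H](C)Oc4cccc(O)c43)ccc(OC)c12 | target

## Step count and risks

Total steps: 9. Longest linear sequence: 8 steps (step 1 or step 2, then steps 3 to 9).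

**Step 8 (key step).** Deprotonation at C4 may be too slow, so that base-induced loss of HCl from the side chain competes. The facial selectivity of the closure may also be lower than the conformational argument predicts.
Fallback, from 9 back to 15:
- Phenol 9 is re-protected (MOMCl, i-Pr2NEt) to give 8.
- With no chloride present, n-BuLi in THF can be used to form {[2-(benzyloxy)-6-(methoxymethoxy)phenyl](4,5-dimethoxynaphthalen-1-yl)methyl}lithium F1.
- F1 opens (S)-2-methyloxirane at the terminal carbon and forms the same C3–C4 bond, giving (2S)-4-[2-(benzyloxy)-6-(methoxymethoxy)phenyl]-4-(4,5-dimethoxynaphthalen-1-yl)butan-2-ol F2 as a mixture of C4 epimers.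
- HCl in MeOH removes the acetal to give 3-(benzyloxy)-2-[(3S)-1-(4,5-dimethoxynaphthalen-1-yl)-3-hydroxybutyl]phenol F3.
- Intramolecular Mitsunobu etherification (PPh3, DIAD) closes O1–C2 with inversion to the (R) centre, giving 15 together with its epimer (2R,4R)-5-(benzyloxy)-4-(4,5-dimethoxynaphthalen-1-yl)-2-methylchromane F4.
- KOt-Bu in DMSO should equilibrate F4 through the C4 carbanion into 15. The same equilibration would serve the main route if only the selectivity of step 8 is at fault.

**Step 3.** Metalation may go astray, by deprotonation of the benzylic methylene of the benzyl ether (followed by Wittig rearrangement) or by lithiation at the other position ortho to the acetal.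
Fallback, from 3 back to 9:
- Resorcinol is converted (MOMCl, i-Pr2NEt) into 1,3-bis(methoxymethoxy)benzene F5.
- n-BuLi gives [2,6-bis(methoxymethoxy)phenyl]lithium F6 without ambiguity.
- Addition to 3 gives [2,6-bis(methoxymethoxy)phenyl](4,5-dimethoxynaphthalen-1-yl)methanol F7.
- Et3SiH and CF3CO2H give 2-[(4,5-dimethoxynaphthalen-1-yl)methyl]benzene-1,3-diol F8.
- Mono-benzylation (BnBr, K2CO3, acetone) returns 9. The price is a statistical step with recycling of F8.

**Step 4.** The diarylmethyl cation or the methoxymethyl cation may alkylate the electron-rich rings (oligomerisation), and the acetal may be reduced to a methyl ether instead of being cleaved.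
Fallback, from 7 back to 9:
- The carbinol is converted (NaH, CS2, MeI) into O-{[2-(benzyloxy)-6-(methoxymethoxy)phenyl](4,5-dimethoxynaphthalen-1-yl)methyl} S-methyl carbonodithioate F9.
- Barton–McCombie deoxygenation (Bu3SnH, AIBN, toluene, 90 °C) gives 8 without any cation.
- Mild methanolysis (HCl, MeOH) then gives 9.

**Step 5.** Coupling at the ortho-substituted phenol may be slow, so that elimination of the activated lactate or alkylation of the hydrazine by-product takes over, with possible erosion of enantiopurity.
Fallback, from 10 and 9 back to 11:
- 10 is converted (Tf2O, 2,6-lutidine, CH2Cl2, −78 °C) into ethyl (2S)-2-{[(trifluoromethyl)sulfonyl]oxy}propanoate F10.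
- The potassium phenoxide of 9 (K2CO3, MeCN, 0 °C) displaces the triflate with inversion to give 11.

## Further compounds

F1 | step 8 | {[2-(benzyloxy)-6-(methoxymethoxy)phenyl](4,5-dimethoxynaphthalen-1-yl)methyl}lithium | [Li]C(c1ccc(OC)c2c(OC)cccc12)c1c(OCOC)cccc1OCc1ccccc1
F2 | step 8 | (2S)-4-[2-(benzyloxy)-6-(methoxymethoxy)phenyl]-4-(4,5-dimethoxynaphthalen-1-yl)butan-2-ol (C4 epimers) | C[C@H](O)CC(c1ccc(OC)c2c(OC)cccc12)c1c(OCOC)cccc1OCc1ccccc1
F3 | step 8 | 3-(benzyloxy)-2-[(3S)-1-(4,5-dimethoxynaphthalen-1-yl)-3-hydroxybutyl]phenol (C1 epimers) | C[C@H](O)CC(c1ccc(OC)c2c(OC)cccc12)c1c(O)cccc1OCc1ccccc1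
F4 | step 8 | (2R,4R)-5-(benzyloxy)-4-(4,5-dimethoxynaphthalen-1-yl)-2-methylchromane | COc1cccc2c([C@H]3C[C@@H](C)Oc4cccc(OCc5ccccc5)c43)ccc(OC)c12
F5 | step 3 | 1,3-bis(methoxymethoxy)benzene | COCOc1cccc(OCOC)c1
F6 | step 3 | [2,6-bis(methoxymethoxy)phenyl]lithium | [Li]c1c(OCOC)cccc1OCOC
F7 | step 3 | [2,6-bis(methoxymethoxy)phenyl](4,5-dimethoxynaphthalen-1-yl)methanol | COc1cccc2c(C(O)c3c(OCOC)cccc3OCOC)ccc(OC)c12
F8 | step 3 | 2-[(4,5-dimethoxynaphthalen-1-yl)methyl]benzene-1,3-diol | COc1cccc2c(Cc3c(O)cccc3O)ccc(OC)c12
F9 | step 4 | O-{[2-(benzyloxy)-6-(methoxymethoxy)phenyl](4,5-dimethoxynaphthalen-1-yl)methyl} S-methyl carbonodithioate | COc1cccc2c(C(OC(=S)SC)c3c(OCOC)cccc3OCc3ccccc3)ccc(OC)c12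
F10 | step 5 | ethyl (2S)-2-{[(trifluoromethyl)sulfonyl]oxy}propanoate | CCOC(=O)[C@H](C)OS(=O)(=O)C(F)(F)F
A1 | alternative 1 | 2-[(1S,3S)-1-(4,5-dimethoxynaphthalen-1-yl)-3-(triisopropylsilyloxy)butyl]-3-(triisopropylsilyloxy)phenol | COc1cccc2c([C@H](C[C@H](C)O[Si](C(C)C)(C(C)C)C(C)C)c3c(O)cccc3O[Si](C(C)C)(C(C)C)C(C)C)ccc(OC)c12
A2 | alternative 1 | (3S,5S)-3-(4,5-dimethoxynaphthalen-1-yl)-1,5-bis(triisopropylsilyloxy)hex-1-yne | COc1cccc2c([C@H](C[C@H](C)O[Si](C(C)C)(C(C)C)C(C)C)C#CO[Si](C(C)C)(C(C)C)C(C)C)ccc(OC)c12
A3 | alternative 1 | cyclobut-2-en-1-one | O=C1C=CC1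
A4 | alternative 2 | (4S)-5-(benzyloxy)-4-(4,5-dimethoxynaphthalen-1-yl)chroman-2-one | COc1cccc2c([C@@H]3CC(=O)Oc4cccc(OCc5ccccc5)c43)ccc(OC)c12
A5 | alternative 2 | (3S)-4-(benzyloxy)-3-(4,5-dimethoxynaphthalen-1-yl)-2,3-dihydro-1H-inden-1-one | COc1cccc2c([C@@H]3CC(=O)c4cccc(OCc5ccccc5)c43)ccc(OC)c12
A6 | alternative 3 | (2R,4S)-2-ethoxy-4-(4,5-dimethoxynaphthalen-1-yl)chroman-5-ol (2,4-cis) | COc1cccc2c([C@@H]3C[C@H](OCC)Oc4cccc(O)c43)ccc(OC)c12
A7 | alternative 3 | 2-[(4,5-dimethoxynaphthalen-1-yl)(hydroxy)methyl]benzene-1,3-diol | COc1cccc2c(C(O)c3c(O)cccc3O)ccc(OC)c12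
A8 | alternative 3 | ethyl vinyl ether (ethoxyethene) | C=COCC
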